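**Strategy.** Ring locants: C1 (OMe), C2 (=CH), C3 (carries C7H2O), C4 (OH), C5 (OBz), C6 (OH). The oxygenated tetrad C1–C6–C5–C4 of the cyclohexene is twofold symmetric about the C5–C6 bond (1,6-cis, 6,5-trans, 5,4-cis). The route therefore cuts C1–C2 and C3–C4, giving a twofold-symmetric dialdehyde from D-tartrate and a C2=C3–C7 unit. In one operation rhodium transfers both alkenyl–boron bonds of a cis-1,2-diborylalkene to the two formyl groups, which closes the six-membered ring and sets C1 and C4. The precursors are the bis-TBS ether of (2S,3S)-tartaric dialdehyde and the PMB ether of cis-2,3-bis(pinacolboryl)allyl alcohol.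

Key step: step 5

Remark: ring compounds carry the locants given above (TBS = tert-butyldimethylsilyl, PMB = 4-methoxybenzyl, pin = pinacolato). The acetal carbon of 10 and 11 is drawn as the aryl-equatorial epimer expected from equilibration; it is removed in step 8. Dialdehyde 3 is used without chromatography.

**Step 1**
Reactants: 1 diethyl D-tartrate, (2S,3S)
Product: 2 diethyl (2S,3S)-2,3-bis(tert-butyldimethylsilyloxy)butanedioate
Conditions: TBSOTf (2.4 equiv), 2,6-lutidine (3 equiv), CH2Cl2, 0 °C to rt
Reagents that add atoms: tert-butyldimethylsilyl triflate, CC(C)(C)[Si](C)(C)OS(=O)(=O)C(F)(F)F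
Why: O-silylation of both secondary hydroxyls with a silyl triflate and a hindered pyridine base is fast even at the second, crowded hydroxyl and touches no stereocentre.

**Step 2**
Reactants: 2 diethyl (2S,3S)-2,3-bis(tert-butyldimethylsilyloxy)butanedioate
Product: 3 (2S,3S)-2,3-bis(tert-butyldimethylsilyloxy)butanedial
Conditions: i-Bu2AlH (DIBAL-H, 2.2 equiv), toluene, −78 °C; MeOH, then aq. KNaC4H4O6 (Rochelle salt), −78 °C to rt
Reagents that add atoms: none
Why: partial reduction of an α-silyloxy ester with i-Bu2AlH stops at the aldehyde because the tetrahedral aluminium hemiacetal is stable at −78 °C and collapses only on work-up, and the α-centres are not enolised under these conditions.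

**Step 3**
Reactants: 4 propargyl alcohol
Product: 5 4-methoxybenzyl prop-2-ynyl ether
Conditions: NaH, THF, 0 °C; PMBCl, Bu4NI (cat.), 0 °C to rt
Reagents that add atoms: 4-methoxybenzyl chloride, COc1ccc(CCl)cc1
Why: Williamson ether synthesis, in which the sodium alkoxide of 4 displaces the benzylic chloride while the alkyne C–H is not deprotonated by NaH.

**Step 4**
Reactants: 5 4-methoxybenzyl prop-2-ynyl ether; 6 bis(pinacolato)diboron
Product: 7 cis-2,3-bis(pinacolatoboryl)prop-2-enyl 4-methoxybenzyl ether (both boryl groups on the same side; E by CIP)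
Conditions: Pt(PPh3)4 (3 mol%), DMF, 80 °C
Reagents that add atoms: bis(pinacolato)diboron (6), CC1(C)OB(OC1(C)C)B1OC(C)(C)C(C)(C)O1
Why: zerovalent platinum inserts into the B–B bond, the alkyne inserts into Pt–B and reductive elimination places both boryl groups on the same face (platinum-catalysed syn-diboration of alkynes), which fixes the cis relationship of the two C–B bonds.

**Step 5**
Reactants: 3 (2S,3S)-2,3-bis(tert-butyldimethylsilyloxy)butanedial; 7 cis-2,3-bis(pinacolatoboryl)prop-2-enyl 4-methoxybenzyl ether
Product: 9 (1R,4R,5R,6R)-5,6-bis(tert-butyldimethylsilyloxy)-3-[(4-methoxybenzyloxy)methyl]cyclohex-2-ene-1,4-diol, via open-chain hydroxy aldehyde boronate 8 (not isolated)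
Conditions: [Rh(cod)OH]2 (5 mol%), K3PO4 (1.0 equiv), degassed 1,4-dioxane/H2O (10:1), 0.02 M, 30 °C, 3 added over 6 h to 7 (1.2 equiv)
Reagents that add atoms: none
Why: Proposed new method: a hydroxorhodium complex of monovalent rhodium should transmetalate the less hindered C2–B bond of 7, the alkenylrhodium inserts one formyl group of 3 to give 8, the new O1 alkoxide sits cis to the remaining boronate at C3 and activates it as an ate complex for the second boron-to-rhodium transfer, and the C3–Rh bond then adds to the second formyl group in a 6-exo-trig closure before hydrolysis returns Rh–OH. The closest known reaction types are the rhodium-catalysed 1,2-addition of alkenyl- and arylboron reagents to aldehydes, the intramolecular addition of alkenylrhodium intermediates to aldehydes in arylative cyclisations of alkynals, and Nozaki–Hiyama–Kishi ring closures. C1 is set by Felkin–Anh attack anti to the C6–OSi bond of the non-chelating silyl ether, which gives the 1,6-cis (erythro) relationship. C4 is set in a half-chair transition state in which the C5–OSi bond is anti to the forming C3–C4 bond and the aldehyde oxygen is pseudo-axial, clear of the C7 methylene, which gives the 4,5-cis relationship. The step needs this double cis selectivity and a 1:1 union: the twofold axis of 3 makes either order of bond formation converge on 9, the syn-diboration fixes the ring alkene geometry, and dilution with slow addition of 3 favours ring closure over oligomers. The C7 oxygen is kept as an ether, a poor leaving group, so that β-oxygen elimination from the C3–Rh species should not compete with carbonyl insertion.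

**Step 6**
Reactants: 9 (1R,4R,5R,6R)-5,6-bis(tert-butyldimethylsilyloxy)-3-[(4-methoxybenzyloxy)methyl]cyclohex-2-ene-1,4-diol
Product: 10 4,7-O-[(R)-4-methoxybenzylidene] acetal of (1R,4R,5R,6R)-5,6-bis(tert-butyldimethylsilyloxy)-3-(hydroxymethyl)cyclohex-2-ene-1,4-diol (O1–H free; aryl cis to C5 on the dioxane ring)
Conditions: DDQ (1.1 equiv), 4 Å MS, CH2Cl2, 0 °C
Reagents that add atoms: none
Why: DDQ oxidises the PMB ether to a benzylic oxocarbenium ion which, in the absence of water, is captured by the neighbouring O4–H as a six-membered acetal (oxidative acetalisation of a PMB ether), so that O7 and O4 are masked together, O1–H remains the only free hydroxyl, and the new acetal carbon should settle as the aryl-equatorial epimer.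

**Step 7**
Reactants: 10 4,7-O-(4-methoxybenzylidene) acetal with free O1–H
Product: 11 1-O-methyl ether of 10, (1R,4R,5R,6R), acetal carbon (R)
Conditions: Me3OBF4 (3 equiv), 1,8-bis(dimethylamino)naphthalene (4 equiv), 4 Å MS, CH2Cl2, 0 °C to rt
Reagents that add atoms: trimethyloxonium tetrafluoroborate, C[O+](C)C.F[B-](F)(F)F
Why: O-methylation with a Meerwein salt and proton sponge alkylates the neutral alcohol without forming an alkoxide, so the 1,2-silyl shift from O6 to O1 that NaH/MeI would risk is avoided and C1 is not touched.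

**Step 8**
Reactants: 11 1-O-methyl-4,7-O-(4-methoxybenzylidene)-5,6-bis-O-TBS compound
Product: 12 (1R,4R,5R,6S)-3-(hydroxymethyl)-1-methoxycyclohex-2-ene-4,5,6-triol (O1/O6 cis, O6/O5 trans, O5/O4 cis)
Conditions: HCl (0.1 M) in MeOH, rt to 40 °C; solid NaHCO3, filter
Reagents that add atoms: none
Why: acid-catalysed methanolysis (transacetalisation of the acetal and solvolysis of both silyl ethers) frees O4, O5, O6 and O7 in one operation, while the allylic methyl ether is stable because ionisation at C1 is disfavoured by the neighbouring C–O bonds.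

**Step 9**
Reactants: 12 (1R,4R,5R,6S)-3-(hydroxymethyl)-1-methoxycyclohex-2-ene-4,5,6-triol
Product: 14 [(3R,4R,5R,6R)-5-(benzoyloxy)-4,6-dihydroxy-3-methoxycyclohex-1-en-1-yl]methyl benzoate, via 4,5-O-dibutylstannylene acetal 13 (not isolated)
Conditions: Bu2SnO (1.1 equiv), MeOH, reflux; evaporate; BzCl (2.1 equiv), 1,4-dioxane, 0 °C to rt
Reagents that add atoms: benzoyl chloride, O=C(Cl)c1ccccc1
Why: stannylene-mediated regioselective acylation, in which the cis-4,5-diol forms the five-membered dibutylstannylene whose equatorial O5 is activated, the primary O7 is acylated as the most accessible hydroxyl with the Sn–O bond taking up HCl, and pseudo-axial O4 and O6 stay free, the pattern known from the 3,6-di-O-benzoylation of galactopyranosides, of which 12 is a carba-analogue.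

**Compound list**
1 | diethyl D-tartrate, diethyl (2S,3S)-2,3-dihydroxybutanedioate | CCOC(=O)[C@@H](O)[C@H](O)C(=O)OCC | starting material
2 | diethyl (2S,3S)-2,3-bis(tert-butyldimethylsilyloxy)butanedioate | CCOC(=O)[C@@H](O[Si](C)(C)C(C)(C)C)[C@H](O[Si](C)(C)C(C)(C)C)C(=O)OCC | intermediate
3 | (2S,3S)-2,3-bis(tert-butyldimethylsilyloxy)butanedial | O=C[C@@H](O[Si](C)(C)C(C)(C)C)[C@H](O[Si](C)(C)C(C)(C)C)C=O | intermediate
4 | propargyl alcohol (prop-2-yn-1-ol) | C#CCO | starting material
5 | 4-methoxybenzyl prop-2-ynyl ether | COc1ccc(COCC#C)cc1 | intermediate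
6 | bis(pinacolato)diboron | CC1(C)OB(OC1(C)C)B1OC(C)(C)C(C)(C)O1 | starting material
7 | cis-2,3-bis(pinacolatoboryl)prop-2-enyl 4-methoxybenzyl ether | COc1ccc(COC/C(B2OC(C)(C)C(C)(C)O2)=C/B2OC(C)(C)C(C)(C)O2)cc1 | intermediate
8 | (2S,3R,4R,5E)-2,3-bis(tert-butyldimethylsilyloxy)-4-hydroxy-7-(4-methoxybenzyloxy)-6-(pinacolatoboryl)hept-5-enal | O=C[C@@H](O[Si](C)(C)C(C)(C)C)[C@H](O[Si](C)(C)C(C)(C)C)[C@H](O)/C=C(\B1OC(C)(C)C(C)(C)O1)COCc1ccc(OC)cc1 | intermediate (not isolated)
9 | (1R,4R,5R,6R)-5,6-bis(tert-butyldimethylsilyloxy)-3-[(4-methoxybenzyloxy)methyl]cyclohex-2-ene-1,4-diol | O[C@H]1[C@@H](O[Si](C)(C)C(C)(C)C)[C@H](O[Si](C)(C)C(C)(C)C)[C@H](O)C=C1COCc2ccc(OC)cc2 | intermediate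
10 | 4,7-O-[(R)-4-methoxybenzylidene] acetal of (1R,4R,5R,6R)-5,6-bis(tert-butyldimethylsilyloxy)-3-(hydroxymethyl)cyclohex-2-ene-1,4-diol | O[C@@H]1C=C2CO[C@@H](c3ccc(OC)cc3)O[C@H]2[C@@H](O[Si](C)(C)C(C)(C)C)[C@@H]1O[Si](C)(C)C(C)(C)C | intermediate
11 | 1-O-methyl ether of 10 | CO[C@@H]1C=C2CO[C@@H](c3ccc(OC)cc3)O[C@H]2[C@@H](O[Si](C)(C)C(C)(C)C)[C@@H]1O[Si](C)(C)C(C)(C)C | intermediate
12 | (1R,4R,5R,6S)-3-(hydroxymethyl)-1-methoxycyclohex-2-ene-4,5,6-triol | CO[C@@H]1C=C(CO)[C@@H](O)[C@@H](O)[C@@H]1O | intermediate
13 | 4,5-O-dibutylstannylene acetal of 12 | CO[C@@H]1C=C(CO)[C@H]2O[Sn](CCCC)(CCCC)O[C@H]2[C@@H]1O | intermediate (not isolated)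
14 | [(3R,4R,5R,6R)-5-(benzoyloxy)-4,6-dihydroxy-3-methoxycyclohex-1-en-1-yl]methyl benzoate | CO[C@@H]1C=C(COC(=O)c2ccccc2)[C@@H](O)[C@@H](OC(=O)c2ccccc2)[C@@H]1O | target

**Step count.** Total: 9 steps. Longest linear sequence: 7 steps (1, 2, 5, 6, 7, 8, 9).

**Steps most likely to fail**

Step 5. The alkenylrhodium intermediates may be protonated by water before they insert the carbonyl group. The dialdehyde may epimerise or lose silanol by β-elimination in the basic aqueous medium. The mono-adduct may rest as its lactol, facial control at C1 or C4 may be poor, and chains may grow instead of rings. The fallback uses known chemistry, sets out from 3 and returns at 9. Dialdehyde 3 is treated with CH2=CHMgBr (1.0 equiv, THF, −78 °C); the first alkoxide closes on the second formyl group, which blocks a second addition and gives (3S,4R,5R)-3,4-bis(tert-butyldimethylsilyloxy)-5-ethenyloxolan-2-ol F1 as a mixture of anomers. Separately, 4-methoxybenzyl alcohol is alkylated with 2,3-dibromopropene (NaH, THF) to give 2-bromoallyl 4-methoxybenzyl ether F2. Bromine–lithium exchange (t-BuLi, Et2O, −78 °C) gives 2-lithioallyl 4-methoxybenzyl ether F3. An excess of this reagent opens the lactol and adds to the freed aldehyde in the Felkin–Anh sense, giving (3R,4R,5R,6R)-4,5-bis(tert-butyldimethylsilyloxy)-2-[(4-methoxybenzyloxy)methyl]octa-1,7-diene-3,6-diol F4. Ring-closing metathesis with the second-generation Grubbs catalyst (CH2Cl2, 40 °C) then forms C2=C3 and gives 9.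

Step 9. Discrimination between O5 and O6 may be poor, O4 may be over-acylated, and the benzoyl group may migrate between the cis oxygens O4 and O5. The fallback sets out from 12 and returns at 14. The primary hydroxyl is benzoylated alone (BzCl 1.05 equiv, 2,4,6-collidine, CH2Cl2, −40 °C) to give the 7-O-benzoate of 12 F5. The cis-4,5-diol is then bound as a tetracoordinate borinate by a catalytic amount of 2-aminoethyl diphenylborinate (Ph2BOCH2CH2NH2, 10 mol%; BzCl, i-Pr2NEt, MeCN, rt), which directs the second benzoyl group to the equatorial O5 and gives 14.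

Step 2. The reduction may run on to the alcohol stage at one terminus or stop short at the other, and the α-centres may epimerise during work-up. The fallback sets out from 2 and returns at 3. Both esters are reduced fully with excess i-Bu2AlH (CH2Cl2, −78 to 0 °C) to (2R,3R)-2,3-bis(tert-butyldimethylsilyloxy)butane-1,4-diol F6. A Swern oxidation ((COCl)2, DMSO, Et3N, CH2Cl2, −78 °C) then gives 3.

**Further compounds**
F1 | step 5 | (3S,4R,5R)-3,4-bis(tert-butyldimethylsilyloxy)-5-ethenyloxolan-2-ol (anomers) | C=C[C@H]1OC(O)[C@@H](O[Si](C)(C)C(C)(C)C)[C@@H]1O[Si](C)(C)C(C)(C)C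
F2 | step 5 | 2-bromoallyl 4-methoxybenzyl ether | C=C(Br)COCc1ccc(OC)cc1
F3 | step 5 | 2-lithioallyl 4-methoxybenzyl ether | [Li]C(=C)COCc1ccc(OC)cc1
F4 | step 5 | (3R,4R,5R,6R)-4,5-bis(tert-butyldimethylsilyloxy)-2-[(4-methoxybenzyloxy)methyl]octa-1,7-diene-3,6-diol | C=C[C@@H](O)[C@@H](O[Si](C)(C)C(C)(C)C)[C@H](O[Si](C)(C)C(C)(C)C)[C@H](O)C(=C)COCc1ccc(OC)cc1
F5 | step 9 | 7-O-benzoate of 12, [(3R,4S,5R,6R)-4,5,6-trihydroxy-3-methoxycyclohex-1-en-1-yl]methyl benzoate | CO[C@@H]1C=C(COC(=O)c2ccccc2)[C@@H](O)[C@@H](O)[C@@H]1O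
F6 | step 2 | (2R,3R)-2,3-bis(tert-butyldimethylsilyloxy)butane-1,4-diol | OC[C@@H](O[Si](C)(C)C(C)(C)C)[C@H](O[Si](C)(C)C(C)(C)C)CO
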